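**Strategy.** Everything rests on disconnecting the benzylic carbinol carbon from C1 of the 3,4-dimethoxyphenyl ring. The feature exploited is that this O-bearing carbon is one CH2O arm of a 2-substituted propane-1,3-diol: as an N,N-diisopropylcarbamate it is deprotonated enantioselectively, which reverses its polarity. In one operation the α-oxy carbanion is united with the nucleophilic aryl carbon of a veratryl pinacol boronate; the 1,2-shift of aryl from boron to carbon and oxidation create the aryl–carbon bond and the (S)-carbinol. The precursor is a primary carbamate that already holds C2 (Evans hydroxymethylation), the anisyl alkene and a silyl-protected second arm; the (Z)-ester is added last by carbonylation of a vinyl iodide.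

Key step: step 7

Remark: simple reagents that only deliver a protecting group, an activating group or one atom (trioxane, TIPSOTf, i-Pr2NCOCl, H2O2, I2, TBSCl, CO) are given with SMILES in the steps and are not numbered.
Assumption: (+)-sparteine mirrors the known pro-S selectivity of (−)-sparteine (it removes the pro-R hydrogen) and overrides the small bias of the C2 centre.

**Step 1**
Reactants: 1 (S)-4-benzyloxazolidin-2-one; 2 pent-4-enoyl chloride
Product: 4 (S)-4-benzyl-3-(pent-4-enoyl)oxazolidin-2-one, via N-lithio oxazolidinone 3 (not isolated)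
Conditions: n-BuLi, THF, −78 °C; then 2, −78 → 0 °C
Reagents that add atoms: none
Why: N-acylation of the lithiated oxazolidinone by the acid chloride (attachment of an Evans auxiliary); no stereocentre is formed.

**Step 2**
Reactants: 4 (S)-4-benzyl-3-(pent-4-enoyl)oxazolidin-2-one
Product: 6 (S)-4-benzyl-3-[(R)-2-(hydroxymethyl)pent-4-enoyl]oxazolidin-2-one, via titanium enolate 5 (not isolated)
Conditions: TiCl4, i-Pr2NEt, CH2Cl2, 0 °C; then 1,3,5-trioxane, TiCl4, 0 °C; aq. NH4Cl
Reagents that add atoms: 1,3,5-trioxane, C1OCOCO1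
Why: Evans titanium-enolate hydroxymethylation: the chelated Z-enolate 5 should be attacked by TiCl4-activated formaldehyde on the face opposite the benzyl group, which sets the (R) centre (the later C2); the terminal alkene tolerates TiCl4, which is why the electron-rich styrene is introduced only afterwards.

**Step 3**
Reactants: 6 (S)-4-benzyl-3-[(R)-2-(hydroxymethyl)pent-4-enoyl]oxazolidin-2-one; 7 4-vinylanisole
Product: 8 (S)-4-benzyl-3-[(2R,4E)-2-(hydroxymethyl)-5-(4-methoxyphenyl)pent-4-enoyl]oxazolidin-2-one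
Conditions: 7 (3 equiv), Grubbs second-generation catalyst (5 mol%), CH2Cl2, 40 °C
Reagents that add atoms: none
Why: olefin cross-metathesis of a terminal alkene with a styrene; thermodynamic control should give the (E)-styrenyl alkene, and the free OH and the imide are tolerated.

**Step 4**
Reactants: 8 (S)-4-benzyl-3-[(2R,4E)-2-(hydroxymethyl)-5-(4-methoxyphenyl)pent-4-enoyl]oxazolidin-2-one
Product: 9 (S)-4-benzyl-3-[(2R,4E)-5-(4-methoxyphenyl)-2-{[(triisopropylsilyl)oxy]methyl}pent-4-enoyl]oxazolidin-2-one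
Conditions: TIPSOTf, 2,6-lutidine, CH2Cl2, −78 → 0 °C
Reagents that add atoms: triisopropylsilyl triflate, CC(C)[Si](OS(=O)(=O)C(F)(F)F)(C(C)C)C(C)C
Why: silylation of a primary alcohol; the bulky TIPS group is chosen because it should resist s-BuLi and silyl migration in the later steps.

**Step 5**
Reactants: 9 (S)-4-benzyl-3-[(2R,4E)-5-(4-methoxyphenyl)-2-{[(triisopropylsilyl)oxy]methyl}pent-4-enoyl]oxazolidin-2-one
Product: 10 (2S,4E)-5-(4-methoxyphenyl)-2-{[(triisopropylsilyl)oxy]methyl}pent-4-en-1-ol
Conditions: LiBH4, MeOH (1 equiv), THF, 0 °C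
Reagents that add atoms: none
Why: reductive cleavage of the N-acyl oxazolidinone to the primary alcohol; the α-centre is not enolised (the descriptor changes only through the CIP ranking) and the auxiliary is released.

**Step 6**
Reactants: 10 (2S,4E)-5-(4-methoxyphenyl)-2-{[(triisopropylsilyl)oxy]methyl}pent-4-en-1-ol
Product: 11 (2S,4E)-5-(4-methoxyphenyl)-2-{[(triisopropylsilyl)oxy]methyl}pent-4-en-1-yl N,N-diisopropylcarbamate
Conditions: i-Pr2NCOCl, Et3N, DMAP (cat.), CH2Cl2, reflux
Reagents that add atoms: N,N-diisopropylcarbamoyl chloride, CC(C)N(C(C)C)C(Cl)=O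
Why: O-carbamoylation of a primary alcohol; the carbamate is the directing group and later the leaving group of step 7.

**Step 7**
Reactants: 11 (2S,4E)-5-(4-methoxyphenyl)-2-{[(triisopropylsilyl)oxy]methyl}pent-4-en-1-yl N,N-diisopropylcarbamate; 12 2-(3,4-dimethoxyphenyl)-4,4,5,5-tetramethyl-1,3,2-dioxaborolane
Product: 16 (1S,2R,4E)-1-(3,4-dimethoxyphenyl)-5-(4-methoxyphenyl)-2-{[(triisopropylsilyl)oxy]methyl}pent-4-en-1-ol, via lithiated carbamate 13 (not isolated), via lithium boronate complex 14 (not isolated), via benzylic boronic ester 15 (not isolated)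
Conditions: s-BuLi, (+)-sparteine, Et2O, −78 °C, 5 h; 12, −78 °C, 1 h; MgBr2·OEt2, then reflux, 12 h; then 2 M NaOH, 30% H2O2, THF, 0 °C → rt
Reagents that add atoms: hydrogen peroxide, OO
Why: Hoppe-type sparteine-mediated lithiation followed by lithiation–borylation (closest known type: Matteson 1,2-metallate homologation): s-BuLi/(+)-sparteine removes the pro-R hydrogen of the OCH2 group of 11 to give the configurationally stable α-oxy organolithium 13, which boronate 12 traps with retention as the ate complex 14. On warming with MgBr2 the aryl group shifts from boron to carbon anti to the departing carbamate (inversion), which forms the aryl–carbon bond in 15, and H2O2/NaOH replaces boron by OH with retention. No ring is closed. The new (S)-carbinol centre is set by the chiral diamine (reagent control), while C2 is untouched because it is not acidic. The step needs lithiation α to the carbamate oxygen in preference to attack on the anisyl alkene or its allylic CH2; the carbamate C=O pre-complexes the base at −78 °C, and cyclisation of 13 onto the alkene would need a four-membered ring. It also needs migration of aryl in preference to a pinacol oxygen, which is the normal course for boronic esters.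

**Step 8**
Reactants: 16 (1S,2R,4E)-1-(3,4-dimethoxyphenyl)-5-(4-methoxyphenyl)-2-{[(triisopropylsilyl)oxy]methyl}pent-4-en-1-ol
Product: 17 (1S,2R)-1-(3,4-dimethoxyphenyl)-2-[(E)-3-(4-methoxyphenyl)prop-2-en-1-yl]propane-1,3-diol
Conditions: TBAF, THF, 0 °C → rt
Reagents that add atoms: none
Why: fluoride cleavage of the silyl ether; no stereocentre is affected.

**Step 9**
Reactants: 18 (E)-crotonaldehyde
Product: 19 (Z)-2-iodobut-2-enal
Conditions: I2, K2CO3, DMAP (20 mol%), THF/H2O 1:1, rt
Reagents that add atoms: iodine, II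
Why: α-iodination of an enal by amine-catalysed conjugate addition, iodination and elimination (Baylis–Hillman-type); the trans CH3/CHO relation of crotonaldehyde is kept, which gives the (Z)-iodide.

**Step 10**
Reactants: 19 (Z)-2-iodobut-2-enal
Product: 20 (Z)-2-iodobut-2-en-1-ol
Conditions: NaBH4, CeCl3·7H2O, MeOH, 0 °C
Reagents that add atoms: none
Why: Luche 1,2-reduction of the enal; the alkene geometry and the C–I bond are kept.

**Step 11**
Reactants: 20 (Z)-2-iodobut-2-en-1-ol
Product: 21 (Z)-tert-butyl[(2-iodobut-2-en-1-yl)oxy]dimethylsilane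
Conditions: TBSCl, imidazole, CH2Cl2, 0 °C → rt
Reagents that add atoms: tert-butyldimethylsilyl chloride, CC(C)(C)[Si](C)(C)Cl
Why: silylation of the primary allylic alcohol, so that it cannot compete as a nucleophile (β-lactone or oligoester formation) in the carbonylation.

**Step 12**
Reactants: 17 (1S,2R)-1-(3,4-dimethoxyphenyl)-2-[(E)-3-(4-methoxyphenyl)prop-2-en-1-yl]propane-1,3-diol; 21 (Z)-tert-butyl[(2-iodobut-2-en-1-yl)oxy]dimethylsilane
Product: 22 (2R,3S)-3-(3,4-dimethoxyphenyl)-3-hydroxy-2-[(E)-3-(4-methoxyphenyl)prop-2-en-1-yl]propyl (Z)-2-{[(tert-butyldimethylsilyl)oxy]methyl}but-2-enoate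
Conditions: 21 (1.2 equiv), CO (1 atm), PdCl2(PPh3)2 (5 mol%), Et3N, DMF, 60 °C
Reagents that add atoms: carbon monoxide, [C-]#[O+]
Why: palladium-catalysed alkoxycarbonylation of a vinyl iodide (oxidative addition, CO insertion, alcoholysis of the acyl-palladium) with retention of the alkene geometry, so that CH3 ends cis to the ester carbonyl; the primary OH of 17 should react in preference to the hindered secondary benzylic OH.

**Step 13**
Reactants: 22 (2R,3S)-3-(3,4-dimethoxyphenyl)-3-hydroxy-2-[(E)-3-(4-methoxyphenyl)prop-2-en-1-yl]propyl (Z)-2-{[(tert-butyldimethylsilyl)oxy]methyl}but-2-enoate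
Product: 23 (2R,3S)-3-(3,4-dimethoxyphenyl)-3-hydroxy-2-[(E)-3-(4-methoxyphenyl)prop-2-en-1-yl]propyl (Z)-2-(hydroxymethyl)but-2-enoate
Conditions: TBAF, AcOH (1:1), THF, 0 °C → rt
Reagents that add atoms: none
Why: buffered fluoride desilylation of the primary allylic silyl ether; the near-neutral medium should avoid acyl migration, alkene isomerisation and ionisation of the benzylic alcohol.

**Compound list**
1 | (S)-4-benzyloxazolidin-2-one | O=C1N[C@@H](Cc2ccccc2)CO1 | starting material
2 | pent-4-enoyl chloride | C=CCCC(Cl)=O | starting material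
3 | N-lithio-(S)-4-benzyloxazolidin-2-one | [Li]N1[C@@H](Cc2ccccc2)COC1=O | intermediate
4 | (S)-4-benzyl-3-(pent-4-enoyl)oxazolidin-2-one | C=CCCC(=O)N1[C@@H](Cc2ccccc2)COC1=O | intermediate
5 | (Z)-trichlorotitanium enolate of 4 | C=CC/C=C(\O[Ti](Cl)(Cl)Cl)N1[C@@H](Cc2ccccc2)COC1=O | intermediate
6 | (S)-4-benzyl-3-[(R)-2-(hydroxymethyl)pent-4-enoyl]oxazolidin-2-one | OC[C@@H](CC=C)C(=O)N1[C@@H](Cc2ccccc2)COC1=O | intermediate
7 | 4-vinylanisole (1-methoxy-4-vinylbenzene) | C=Cc1ccc(OC)cc1 | starting material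
8 | (S)-4-benzyl-3-[(2R,4E)-2-(hydroxymethyl)-5-(4-methoxyphenyl)pent-4-enoyl]oxazolidin-2-one | OC[C@@H](C/C=C/c1ccc(OC)cc1)C(=O)N1[C@@H](Cc2ccccc2)COC1=O | intermediate
9 | (S)-4-benzyl-3-[(2R,4E)-5-(4-methoxyphenyl)-2-{[(triisopropylsilyl)oxy]methyl}pent-4-enoyl]oxazolidin-2-one | CC(C)[Si](OC[C@@H](C/C=C/c1ccc(OC)cc1)C(=O)N1[C@@H](Cc2ccccc2)COC1=O)(C(C)C)C(C)C | intermediate
10 | (2S,4E)-5-(4-methoxyphenyl)-2-{[(triisopropylsilyl)oxy]methyl}pent-4-en-1-ol | CC(C)[Si](OC[C@@H](C/C=C/c1ccc(OC)cc1)CO)(C(C)C)C(C)C | intermediate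
11 | (2S,4E)-5-(4-methoxyphenyl)-2-{[(triisopropylsilyl)oxy]methyl}pent-4-en-1-yl N,N-diisopropylcarbamate | CC(C)[Si](OC[C@@H](C/C=C/c1ccc(OC)cc1)COC(=O)N(C(C)C)C(C)C)(C(C)C)C(C)C | intermediate
12 | 2-(3,4-dimethoxyphenyl)-4,4,5,5-tetramethyl-1,3,2-dioxaborolane | COc1ccc(B2OC(C)(C)C(C)(C)O2)cc1OC | starting material
13 | (1R,2R)-1-lithio derivative of 11 (Li in place of the pro-R hydrogen of OCH2, sparteine-complexed) | CC(C)[Si](OC[C@@H](C/C=C/c1ccc(OC)cc1)[C@@H]([Li])OC(=O)N(C(C)C)C(C)C)(C(C)C)C(C)C | intermediate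
14 | lithium boronate complex (boron of 12 bound to C1 of 13 with retention) | CC(C)[Si](OC[C@@H](C/C=C/c1ccc(OC)cc1)[C@@H]([B-]1(c2ccc(OC)c(OC)c2)OC(C)(C)C(C)(C)O1)OC(=O)N(C(C)C)C(C)C)(C(C)C)C(C)C.[Li+] | intermediate
15 | 2-[(1S,2S,4E)-1-(3,4-dimethoxyphenyl)-5-(4-methoxyphenyl)-2-{[(triisopropylsilyl)oxy]methyl}pent-4-en-1-yl]-4,4,5,5-tetramethyl-1,3,2-dioxaborolane | CC(C)[Si](OC[C@@H](C/C=C/c1ccc(OC)cc1)[C@H](B1OC(C)(C)C(C)(C)O1)c1ccc(OC)c(OC)c1)(C(C)C)C(C)C | intermediate
16 | (1S,2R,4E)-1-(3,4-dimethoxyphenyl)-5-(4-methoxyphenyl)-2-{[(triisopropylsilyl)oxy]methyl}pent-4-en-1-ol | CC(C)[Si](OC[C@@H](C/C=C/c1ccc(OC)cc1)[C@H](O)c1ccc(OC)c(OC)c1)(C(C)C)C(C)C | intermediate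
17 | (1S,2R)-1-(3,4-dimethoxyphenyl)-2-[(E)-3-(4-methoxyphenyl)prop-2-en-1-yl]propane-1,3-diol | OC[C@@H](C/C=C/c1ccc(OC)cc1)[C@H](O)c1ccc(OC)c(OC)c1 | intermediate
18 | (E)-crotonaldehyde | C/C=C/C=O | starting material
19 | (Z)-2-iodobut-2-enal | C/C=C(\I)C=O | intermediate
20 | (Z)-2-iodobut-2-en-1-ol | C/C=C(\I)CO | intermediate
21 | (Z)-tert-butyl[(2-iodobut-2-en-1-yl)oxy]dimethylsilane | C/C=C(\I)CO[Si](C)(C)C(C)(C)C | intermediate
22 | (2R,3S)-3-(3,4-dimethoxyphenyl)-3-hydroxy-2-[(E)-3-(4-methoxyphenyl)prop-2-en-1-yl]propyl (Z)-2-{[(tert-butyldimethylsilyl)oxy]methyl}but-2-enoate | C/C=C(/CO[Si](C)(C)C(C)(C)C)C(=O)OC[C@@H](C/C=C/c1ccc(OC)cc1)[C@H](O)c1ccc(OC)c(OC)c1 | intermediate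
23 | (2R,3S)-3-(3,4-dimethoxyphenyl)-3-hydroxy-2-[(E)-3-(4-methoxyphenyl)prop-2-en-1-yl]propyl (Z)-2-(hydroxymethyl)but-2-enoate | C/C=C(/CO)C(=O)OC[C@@H](C/C=C/c1ccc(OC)cc1)[C@H](O)c1ccc(OC)c(OC)c1 | target

**Step count.** Total: 13 steps. Longest linear sequence: 10 steps (steps 1–8, 12, 13); the vinyl iodide branch is steps 9–11.

**Steps most likely to fail**

Step 7. The base may deprotonate the allylic CH2 or add to the anisyl alkene instead of lithiating next to the carbamate oxygen. The pairing of (+)-sparteine with the C2 centre may be mismatched, which would lower the facial selectivity of the deprotonation. The 1,2-shift in the hindered ate complex may also stay incomplete. The fallback uses carbonyl chemistry and sets out from alcohol 10. Dess–Martin oxidation should give (R,E)-5-(4-methoxyphenyl)-2-{[(triisopropylsilyl)oxy]methyl}pent-4-enal F1. Addition of 3,4-dimethoxyphenylmagnesium bromide (THF, −78 °C) should give (2R,E)-1-(3,4-dimethoxyphenyl)-5-(4-methoxyphenyl)-2-{[(triisopropylsilyl)oxy]methyl}pent-4-en-1-ol as a mixture of C1 epimers F2. A second Dess–Martin oxidation should converge both epimers to (R,E)-1-(3,4-dimethoxyphenyl)-5-(4-methoxyphenyl)-2-{[(triisopropylsilyl)oxy]methyl}pent-4-en-1-one F3. Reagent-controlled Corey–Bakshi–Shibata reduction with the methyl oxazaborolidine of the required handedness and catecholborane (aryl as the large group, by analogy with acetophenone) should then give the (S)-carbinol, and the route is rejoined at 16.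

Step 12. The acyl-palladium may turn over slowly with a stoichiometric, β-branched alcohol, the secondary benzylic OH may be acylated in competition, or palladium hydride may isomerise an alkene. The fallback sets out from vinyl iodide 21. Iodine–lithium exchange (t-BuLi, Et2O, −78 °C) and carboxylation with CO2 should give (Z)-2-{[(tert-butyldimethylsilyl)oxy]methyl}but-2-enoic acid F4 with retention of geometry. Mitsunobu esterification of F4 with diol 17 (PPh3, DIAD, THF, 0 °C) then has the carboxylate displace the activated primary alcohol. The acid is never activated as an acyl donor, so the Z geometry should hold, and the route is rejoined at 22.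

Step 3. The cross-metathesis may give a statistical mixture, homodimerise the styrene, or stall through coordination of ruthenium by the β-hydroxy imide. The fallback sets out from 6: a Mizoroki–Heck arylation with 4-iodoanisole (Pd(OAc)2, Bu4NCl, NaHCO3, DMF, 70 °C) should give the (E)-styrenyl alkene directly and rejoin the route at 8. This fallback makes no new compound (F0).

**Further compounds**
F1 | step 7 | (R,E)-5-(4-methoxyphenyl)-2-{[(triisopropylsilyl)oxy]methyl}pent-4-enal | CC(C)[Si](OC[C@@H](C/C=C/c1ccc(OC)cc1)C=O)(C(C)C)C(C)C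
F2 | step 7 | (2R,E)-1-(3,4-dimethoxyphenyl)-5-(4-methoxyphenyl)-2-{[(triisopropylsilyl)oxy]methyl}pent-4-en-1-ol, mixture of C1 epimers | CC(C)[Si](OC[C@@H](C/C=C/c1ccc(OC)cc1)C(O)c1ccc(OC)c(OC)c1)(C(C)C)C(C)C
F3 | step 7 | (R,E)-1-(3,4-dimethoxyphenyl)-5-(4-methoxyphenyl)-2-{[(triisopropylsilyl)oxy]methyl}pent-4-en-1-one | CC(C)[Si](OC[C@@H](C/C=C/c1ccc(OC)cc1)C(=O)c1ccc(OC)c(OC)c1)(C(C)C)C(C)C
F4 | step 12 | (Z)-2-{[(tert-butyldimethylsilyl)oxy]methyl}but-2-enoic acid | C/C=C(/CO[Si](C)(C)C(C)(C)C)C(=O)O
F0 | step 3 | none | none
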